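(The readings stem from a simulated flask for an exercise, and the scatter is random.)

Amounts first: the elm flask holds 0.0500 M of Xa and 0.0600 M of Xb, yet at 8.5 h you read 0.03168 M of Xp, which is 63.4% of the Xa, and over the last step c(Xp) rose by 4.40 × 10⁻⁴ M.

| setting | elm | oak | larch | cedar | ash |
|---|---|---|---|---|---|
| Xa | 0.0500 M | 0.0200 M | 0.0500 M | 0.0250 M | 0.0500 M |
| Xb | 0.0600 M | 0.0300 M | 0.0300 M | 0.0600 M | 0.0600 M |
| time |  |  |  |  | 21 h |

| elm run: time / h | elm run: [Xp] / M | oak run: time / h | oak run: [Xp] / M | larch run: time / h | larch run: [Xp] / M | cedar run: time / h | cedar run: [Xp] / M |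
|---|---|---|---|---|---|---|---|
| 1.7 | 0.01813 | 1.7 | 0.00629 | 1.7 | 0.01068 | 1.7 | 0.01092 |
| 3.4 | 0.02592 | 3.4 | 0.00938 | 3.4 | 0.01528 | 3.4 | 0.01558 |
| 5.1 | 0.02949 | 5.1 | 0.01110 | 5.1 | 0.01735 | 5.1 | 0.01781 |
| 6.8 | 0.03124 | 6.8 | 0.01151 | 6.8 | 0.01821 | 6.8 | 0.01869 |
| 8.5 | 0.03168 | 8.5 | 0.01122 | 8.5 | 0.01862 | 8.5 | 0.01900 |

(scatter of a reading: 2 × 10⁻⁴ M)

* reaction order in [Xa] at the outset, round the charge of the elm run, defined at two percent of the Xa turned into Xp (one fixed amount of Xp, the same in the runs compared)
* reaction order in [Xb] at the outset, round the charge of the elm run, defined at two percent of the Xa turned into Xp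
* Xp in the ash run at 21 h, as a share of the Xa charged

- Overall: Xa + Xb -> Xp.
- Constant volume, constant temperature.
- "The second partner" is Xb.
- An order is taken over about fifteen percent of the charge, up and down.

Look at the steps between readings. In elm, the second step is 0.458 of the first, and the third is 0.490 of the second. So I take the gap to the plateau as shrinking by a constant factor. Call the time in which that gap falls by a factor e the fade time, an apparent first-order time constant:

fade time, elm = step width / ln(first step / second step) = 2.18 h

The same reckoning on larch gives 2.13 h.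

You can now reach the elm plateau by two ways that share no reading. The first sums the remaining steps of elm's early readings as a geometric series:

plateau = 0.0325 M

The second ignores those readings, takes elm's last reading and corrects it with larch's fade time:

plateau = 0.0323 M

They differ by 2.35 × 10⁻⁴ M, against a scatter of 2 × 10⁻⁴ M on each reading, so I trust them and take the mean, 0.0324 M.

Ash has elm's charge, and 21 h is 9.63 fade times, which on this reckoning leaves 0.00655% of the gap open. My figure for ash is therefore 64.8% of the Xa charged.

For the orders I have cruder means. First readings, elm over cedar, give 0.731 in Xa, and elm over larch give 0.763 in Xb. Each is an average across a halving, and by then the Xp read in elm already equals 36.3% of its Xa, so I hold them loosely.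

The forecast, for which the runs point to “something common dying”, says 0.75 in Xa, 0.77 in Xb and 65% for ash.

The flask gives 64.8% for ash, with orders of 0.73 in Xa and 0.62 in Xb.

    Xa + Xb ⇌ Xi, settled at all times (42.10 M⁻¹)
    Xi → Xp (0.5976 h⁻¹)
    2 Xa → X (10.69 M⁻¹ h⁻¹)
    Xa → Q (0.2009 h⁻¹)

Elm over larch, at the fixed amount of Xp, has a rate ratio of 1.70, an order of 0.762 across the halving, above the value round the elm charge. Now carry elm's fade time to cedar. Cedar's last reading then gives a plateau of 0.0194 M, so Xp should reach half of cedar's Xa at 2.25 h; cedar gets there at 2.12 h.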